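C8–CH2 is cut last, giving an (S)-lavandulylzinc reagent and a complete (2S)-8-chloroflavanone; before that C2–aryl (conjugate arylation of a chromone), then O1–C2/C2–C3 (chromone from a methyl ketone and a one-carbon unit), then C4a–C4 (acylation) and C8–Cl.
The enabling feature is that C8 lies between O1 (on C8a) and O7 (on C7). With ring C opened at C4–C4a, ring A is 5-methoxyresorcinol bis-MOM ether, where this carbon sits on the mirror plane between two identical OMOM groups. Doubly directed lithiation puts chlorine exactly there; the two remaining ring CH are equivalent, so acylation cannot give a regioisomer, and the C–Cl bond survives the second lithiation to become the coupling handle.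
Forward: the lavandulyl unit is made (auxiliary alkylation, reduction, iodide); ring A is protected, chlorinated and acetylated; ring C is closed as a chromone and turned into the flavanone by asymmetric 1,4-arylation (ring B arrives intact); the two halves are joined at C8–CH2; the MOM groups are removed.
Stereochemistry: the lavandulyl centre comes from oxazolidinone-controlled α-alkylation of a senecioyl dienolate (S in lavandulol, 2R in the target by a CIP priority change only); C2 (S) comes from the ligand-controlled rhodium conjugate addition; the base-free coupling touches neither.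

Key step: step 11

Assumption: in step 10 the (S)-ligand is taken to give the 2S product, by analogy with the sense of (S)-biaryl bisphosphines in Hayashi–Miyaura additions to cyclic enones; the ligand antipode is used if a model run shows the opposite sense.

Step 1
Reactants: 1 (S)-4-benzyl-1,3-oxazolidin-2-one; 2 3-methylbut-2-enoyl chloride
Product: 4 (S)-4-benzyl-3-(3-methylbut-2-enoyl)-1,3-oxazolidin-2-one, via lithium oxazolidinide 3 (not isolated)
Conditions: n-BuLi, THF, −78 °C; then 2, −78 → 0 °C
Reagents that add atoms: none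
Why: N-acylation of the lithiated oxazolidinone by an acid chloride is the standard entry to Evans N-enoyl imides; no stereocentre is formed and the auxiliary centre is untouched.

Step 2
Reactants: 4 (S)-4-benzyl-3-(3-methylbut-2-enoyl)-1,3-oxazolidin-2-one; 5 prenyl bromide (1-bromo-3-methylbut-2-ene)
Product: 7 (S)-4-benzyl-3-[(2S)-5-methyl-2-(prop-1-en-2-yl)hex-4-enoyl]-1,3-oxazolidin-2-one, via sodium dienolate 6 (not isolated)
Conditions: NaHMDS (1.05 equiv), THF, −78 °C; then 5, −78 → −40 °C
Reagents that add atoms: none
Why: γ-deprotonation gives the chelated (Z)-dienolate 6, which is alkylated at Cα (the kinetic site of metal dienolates) on the face away from the benzyl group, a deconjugative Evans alkylation that sets the lavandulyl stereocentre as S and leaves the isopropenyl group out of conjugation.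

Step 3
Reactants: 7 (S)-4-benzyl-3-[(2S)-5-methyl-2-(prop-1-en-2-yl)hex-4-enoyl]-1,3-oxazolidin-2-one
Product: 8 (S)-lavandulol, (2S)-5-methyl-2-(prop-1-en-2-yl)hex-4-en-1-ol
Conditions: LiBH4, MeOH (1 equiv), Et2O, 0 °C
Reagents that add atoms: none
Why: borohydride reduction cleaves the exocyclic imide carbonyl of an N-acyl oxazolidinone to the primary alcohol without a base strong enough to epimerise or conjugate the β,γ-unsaturated α-centre, and returns the auxiliary.

Step 4
Reactants: 8 (S)-lavandulol
Product: 9 (S)-lavandulyl iodide, (2S)-1-iodo-5-methyl-2-(prop-1-en-2-yl)hex-4-ene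
Conditions: I2, PPh3, imidazole, CH2Cl2, 0 °C → rt
Reagents that add atoms: iodine, II
Why: Appel-type (Garegg–Samuelsson) iodination replaces the primary hydroxyl by SN2 at CH2, so the adjacent stereocentre is not involved.

Step 5
Reactants: 10 5-methoxyresorcinol (5-methoxybenzene-1,3-diol)
Product: 11 1-methoxy-3,5-bis(methoxymethoxy)benzene
Conditions: MOMCl, i-Pr2NEt, CH2Cl2, 0 °C → rt
Reagents that add atoms: chloromethyl methyl ether, COCCl
Why: O-alkylation of both phenols installs two identical acetals that are strong ortho-directing groups for lithiation and keeps the arene mirror-symmetric.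

Step 6
Reactants: 11 1-methoxy-3,5-bis(methoxymethoxy)benzene
Product: 13 2-chloro-5-methoxy-1,3-bis(methoxymethoxy)benzene, via 2-lithio arene 12 (not isolated)
Conditions: n-BuLi, THF, 0 °C → rt; then C2Cl6, −78 °C → rt
Reagents that add atoms: hexachloroethane, ClC(Cl)(Cl)C(Cl)(Cl)Cl
Why: directed ortho-metalation: the carbon between the two OMOM groups should be lithiated preferentially because both acetals chelate lithium there (OMOM outranks OMe as a directing group, and warming lets the aryllithiums settle on this doubly chelated species), and hexachloroethane then transfers electrophilic chlorine.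

Step 7
Reactants: 13 2-chloro-5-methoxy-1,3-bis(methoxymethoxy)benzene
Product: 15 1-[3-chloro-6-methoxy-2,4-bis(methoxymethoxy)phenyl]ethan-1-one, via aryllithium 14 (not isolated)
Conditions: s-BuLi, TMEDA, THF, −78 °C; then MeCON(OMe)Me, −78 → 0 °C
Reagents that add atoms: N-methoxy-N-methylacetamide, CC(=O)N(C)OC
Why: second directed ortho-metalation: the only ring hydrogens left are the two equivalent ones between OMOM and OMe, the aryl chloride neither exchanges nor eliminates at −78 °C (no hydrogen ortho to Cl), and the Weinreb amide stops at the methyl ketone.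

Step 8
Reactants: 15 1-[3-chloro-6-methoxy-2,4-bis(methoxymethoxy)phenyl]ethan-1-one
Product: 17 8-chloro-7-hydroxy-5-methoxy-4H-chromen-4-one, via enaminone 16 (not isolated)
Conditions: Me2NCH(OMe)2, toluene, 100 °C; evaporate; then conc. HCl, MeOH, 50 °C
Reagents that add atoms: N,N-dimethylformamide dimethyl acetal, COC(OC)N(C)C
Why: condensation of the methyl ketone with the amide acetal gives the enaminone, and methanolic HCl then cleaves both MOM acetals so that the phenol ortho to the ketone adds to the β-carbon and expels dimethylamine, the standard enaminone route to chromones; no alkene is present yet, so strong acid is harmless.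

Step 9
Reactants: 17 8-chloro-7-hydroxy-5-methoxy-4H-chromen-4-one
Product: 18 8-chloro-5-methoxy-7-(methoxymethoxy)-4H-chromen-4-one
Conditions: MOMCl, i-Pr2NEt, CH2Cl2, 0 °C → rt
Reagents that add atoms: chloromethyl methyl ether, COCCl
Why: the acidic 7-OH (a vinylogous acid) is re-protected as its MOM ether so that the chromone is a neutral acceptor in the conjugate addition and the final deprotection is a single operation.

Step 10
Reactants: 18 8-chloro-5-methoxy-7-(methoxymethoxy)-4H-chromen-4-one; 19 [2-(methoxymethoxy)phenyl]boronic acid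
Product: 20 (2S)-8-chloro-5-methoxy-7-(methoxymethoxy)-2-[2-(methoxymethoxy)phenyl]-2,3-dihydro-4H-chromen-4-one
Conditions: [Rh(OH)(cod)]2 (2.5 mol %), (S)-MeO-F12-BIPHEP (5.5 mol %), 19 (3 equiv), toluene/H2O, 30 °C
Reagents that add atoms: none
Why: rhodium-catalysed asymmetric 1,4-addition of an arylboronic acid to a chromone (Hayashi–Miyaura type): aryl–Rh adds across C2=C3 from the face dictated by the C2-symmetric bisphosphine, setting C2 as S, and water protonates the rhodium enolate under base-free conditions that should not open the ring; the C8–Cl bond is inert to Rh(I).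

Step 11
Reactants: 9 (S)-lavandulyl iodide; 20 (2S)-8-chloro-5-methoxy-7-(methoxymethoxy)-2-[2-(methoxymethoxy)phenyl]-2,3-dihydro-4H-chromen-4-one
Product: 22 (2S)-5-methoxy-7-(methoxymethoxy)-2-[2-(methoxymethoxy)phenyl]-8-[(2R)-5-methyl-2-(prop-1-en-2-yl)hex-4-en-1-yl]-2,3-dihydro-4H-chromen-4-one, via lavandulylzinc iodide 21 (not isolated)
Conditions: Zn dust (BrCH2CH2Br/TMSCl-activated), LiCl, THF, 35 °C; then 20, Pd-PEPPSI-IPent (5 mol %), THF/NMP, 50 °C
Reagents that add atoms: none
Why: Zinc inserts into the primary C–I bond of 9 to give alkylzinc 21, whose stereocentre is β to the metal and not involved; Pd(0)–NHC then inserts into the C8–Cl bond of 20, transmetalation delivers the lavandulyl CH2 to palladium, and reductive elimination forms the C8–CH2 bond. The closest known reaction type is the Negishi coupling of primary alkylzinc halides with hindered, electron-rich aryl chlorides under bulky NHC- or biarylphosphine-palladium catalysis. No ring is closed and no stereocentre is created; both existing centres are spectators, because the coupling is base-free (the base-labile C2 is never exposed to phenoxide or enolate chemistry) and because the bulky ligand should make reductive elimination faster than β-hydride elimination, so palladium cannot walk to the lavandulyl methine. The selectivity needed is C8 over C6, and the substrate secures it: the chlorine was placed on the mirror-plane carbon between the two oxygens before ring C existed, it is the only halogen in 20, and organozinc reagents do not add to the C4 ketone or attack the MOM acetals. Chloride is used because, unlike bromide or iodide, it survives the lithiation of step 7.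

Step 12
Reactants: 22 (2S)-5-methoxy-7-(methoxymethoxy)-2-[2-(methoxymethoxy)phenyl]-8-[(2R)-5-methyl-2-(prop-1-en-2-yl)hex-4-en-1-yl]-2,3-dihydro-4H-chromen-4-one
Product: 23 kushenol R, (2S)-7-hydroxy-2-(2-hydroxyphenyl)-5-methoxy-8-[(2R)-5-methyl-2-(prop-1-en-2-yl)hex-4-en-1-yl]-2,3-dihydro-4H-chromen-4-one
Conditions: HCl (1.25 M in MeOH), 0 °C → rt
Reagents that add atoms: none
Why: acid-catalysed methanolysis of the two aryl MOM acetals liberates 7-OH and 2′-OH; dilute methanolic HCl at or below room temperature should not protonate the alkenes, and without base the ring-opening pathway that racemises flavanones is not available.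

Compound list
1 | (S)-4-benzyl-1,3-oxazolidin-2-one | O=C1N[C@@H](Cc2ccccc2)CO1 | starting material
2 | 3-methylbut-2-enoyl chloride | CC(C)=CC(=O)Cl | starting material
3 | lithium (S)-4-benzyl-2-oxo-1,3-oxazolidin-3-ide | [Li]N1[C@@H](Cc2ccccc2)COC1=O | intermediate
4 | (S)-4-benzyl-3-(3-methylbut-2-enoyl)-1,3-oxazolidin-2-one | CC(C)=CC(=O)N1[C@@H](Cc2ccccc2)COC1=O | intermediate
5 | prenyl bromide (1-bromo-3-methylbut-2-ene) | CC(C)=CCBr | starting material
6 | sodium (Z)-dienolate of 4 | C=C(C)/C=C(\O[Na])N1[C@@H](Cc2ccccc2)COC1=O | intermediate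
7 | (S)-4-benzyl-3-[(2S)-5-methyl-2-(prop-1-en-2-yl)hex-4-enoyl]-1,3-oxazolidin-2-one | C=C(C)[C@H](CC=C(C)C)C(=O)N1[C@@H](Cc2ccccc2)COC1=O | intermediate
8 | (S)-lavandulol, (2S)-5-methyl-2-(prop-1-en-2-yl)hex-4-en-1-ol | C=C(C)[C@H](CC=C(C)C)CO | intermediate
9 | (S)-lavandulyl iodide, (2S)-1-iodo-5-methyl-2-(prop-1-en-2-yl)hex-4-ene | C=C(C)[C@H](CC=C(C)C)CI | intermediate
10 | 5-methoxyresorcinol (5-methoxybenzene-1,3-diol) | COc1cc(O)cc(O)c1 | starting material
11 | 1-methoxy-3,5-bis(methoxymethoxy)benzene | COCOc1cc(OC)cc(OCOC)c1 | intermediate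
12 | [4-methoxy-2,6-bis(methoxymethoxy)phenyl]lithium | [Li]c1c(OCOC)cc(OC)cc1OCOC | intermediate
13 | 2-chloro-5-methoxy-1,3-bis(methoxymethoxy)benzene | COCOc1cc(OC)cc(OCOC)c1Cl | intermediate
14 | [3-chloro-6-methoxy-2,4-bis(methoxymethoxy)phenyl]lithium | [Li]c1c(OC)cc(OCOC)c(Cl)c1OCOC | intermediate
15 | 1-[3-chloro-6-methoxy-2,4-bis(methoxymethoxy)phenyl]ethan-1-one | CC(=O)c1c(OC)cc(OCOC)c(Cl)c1OCOC | intermediate
16 | (E)-1-[3-chloro-6-methoxy-2,4-bis(methoxymethoxy)phenyl]-3-(dimethylamino)prop-2-en-1-one | CN(C)/C=C/C(=O)c1c(OC)cc(OCOC)c(Cl)c1OCOC | intermediate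
17 | 8-chloro-7-hydroxy-5-methoxy-4H-chromen-4-one | COc1cc(O)c(Cl)c2occc(=O)c12 | intermediate
18 | 8-chloro-5-methoxy-7-(methoxymethoxy)-4H-chromen-4-one | COCOc1cc(OC)c2c(=O)ccoc2c1Cl | intermediate
19 | [2-(methoxymethoxy)phenyl]boronic acid | COCOc1ccccc1B(O)O | starting material
20 | (2S)-8-chloro-5-methoxy-7-(methoxymethoxy)-2-[2-(methoxymethoxy)phenyl]-2,3-dihydro-4H-chromen-4-one | COCOc1cc(OC)c2c(c1Cl)O[C@H](c1ccccc1OCOC)CC2=O | intermediate
21 | [(2S)-5-methyl-2-(prop-1-en-2-yl)hex-4-en-1-yl]zinc iodide | C=C(C)[C@H](CC=C(C)C)C[Zn]I | intermediate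
22 | (2S)-5-methoxy-7-(methoxymethoxy)-2-[2-(methoxymethoxy)phenyl]-8-[(2R)-5-methyl-2-(prop-1-en-2-yl)hex-4-en-1-yl]-2,3-dihydro-4H-chromen-4-one | C=C(C)[C@H](CC=C(C)C)Cc1c(OCOC)cc(OC)c2c1O[C@H](c1ccccc1OCOC)CC2=O | intermediate
23 | kushenol R, (2S)-7-hydroxy-2-(2-hydroxyphenyl)-5-methoxy-8-[(2R)-5-methyl-2-(prop-1-en-2-yl)hex-4-en-1-yl]-2,3-dihydro-4H-chromen-4-one | C=C(C)[C@H](CC=C(C)C)Cc1c(O)cc(OC)c2c1O[C@H](c1ccccc1O)CC2=O | target

Total step count: 12. Longest linear sequence: 8 steps (steps 5–12, from 5-methoxyresorcinol 10); the lavandulyl branch is 4 steps to the coupling.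

Steps most likely to fail

Step 11. Oxidative addition into the doubly ortho-oxygenated, electron-rich C8–Cl bond may be slow, so that β-hydride elimination from the lavandulyl–palladium species (reduction of the chloride, loss of the side chain as a diene) or zinc-salt-assisted ring opening at C2 competes. The fallback makes the same bond first, on a simple aryl iodide, and builds ring C around it. Compound 11 is lithiated as in step 6 and quenched with iodine to give 2-iodo-5-methoxy-1,3-bis(methoxymethoxy)benzene F1. Negishi coupling of F1 with 21 (Pd(OAc)2/SPhos, THF, rt) should give 5-methoxy-1,3-bis(methoxymethoxy)-2-[(2R)-5-methyl-2-(prop-1-en-2-yl)hex-4-en-1-yl]benzene F2. Ortho-lithiation and acetylation as in step 7 give the lavandulyl acetophenone F3; the amide acetal/methanolic HCl sequence of step 8 gives 7-hydroxy-5-methoxy-8-lavandulylchromone F4; MOM protection gives 5-methoxy-7-(methoxymethoxy)-8-lavandulylchromone F5. Rhodium-catalysed addition of 19 as in step 10 then returns to the route at 22.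

Step 10. The ortho-substituted boronic acid may transfer its aryl group slowly, so that protodeboronation outruns addition, or the facial selectivity at C2 may be insufficient. The fallback sets C2 by an aldol reaction and closes ring C by C–O bond formation with inversion. Acetophenone 15 is converted into its diisopinocampheylboron enolate (Ipc2BCl antipode chosen for the 3R carbinol, Et3N) and added to 2-(methoxymethoxy)benzaldehyde to give the (3R)-aldol F6. Chelation-controlled removal of the MOM group ortho to the ketone (MgBr2·OEt2) gives the (3R)-hydroxy ketone with a free ortho-phenol F7. Mitsunobu cyclisation (PPh3, DIAD, THF, 0 °C) closes O1–C2 with inversion and returns to the route at 20.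

Step 12. Acid may trigger cyclisation of the freed 7-OH onto the isopropenyl or prenyl alkene, or flavanone–chalcone ring–chain equilibration that erodes C2 (the 2′-oxygenated aryl group stabilises the benzylic cation). The fallback carries fluoride-labile silyl ethers instead, so that no protic acid is used once C2 and the alkenes are present. Chromone 17 is silylated (TBSCl, imidazole, DMF) to 7-[(tert-butyldimethylsilyl)oxy]-8-chloro-5-methoxy-4H-chromen-4-one F8. Rhodium-catalysed addition of purchased [2-(tert-butyldimethylsilyloxy)phenyl]boronic acid as in step 10 gives the bis-silyl (2S)-8-chloroflavanone F9; Negishi coupling with 21 as in step 11 gives bis-silyl kushenol R F10. Desilylation with TBAF buffered by AcOH (THF, 0 °C) returns to the route at 23.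

Further compounds
F1 | step 11 | 2-iodo-5-methoxy-1,3-bis(methoxymethoxy)benzene | COCOc1cc(OC)cc(OCOC)c1I
F2 | step 11 | 5-methoxy-1,3-bis(methoxymethoxy)-2-[(2R)-5-methyl-2-(prop-1-en-2-yl)hex-4-en-1-yl]benzene | C=C(C)[C@H](CC=C(C)C)Cc1c(OCOC)cc(OC)cc1OCOC
F3 | step 11 | 1-{6-methoxy-2,4-bis(methoxymethoxy)-3-[(2R)-5-methyl-2-(prop-1-en-2-yl)hex-4-en-1-yl]phenyl}ethan-1-one | C=C(C)[C@H](CC=C(C)C)Cc1c(OCOC)cc(OC)c(C(C)=O)c1OCOC
F4 | step 11 | 7-hydroxy-5-methoxy-8-[(2R)-5-methyl-2-(prop-1-en-2-yl)hex-4-en-1-yl]-4H-chromen-4-one | C=C(C)[C@H](CC=C(C)C)Cc1c(O)cc(OC)c2c(=O)ccoc12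
F5 | step 11 | 5-methoxy-7-(methoxymethoxy)-8-[(2R)-5-methyl-2-(prop-1-en-2-yl)hex-4-en-1-yl]-4H-chromen-4-one | C=C(C)[C@H](CC=C(C)C)Cc1c(OCOC)cc(OC)c2c(=O)ccoc12
F6 | step 10 | (3R)-1-[3-chloro-6-methoxy-2,4-bis(methoxymethoxy)phenyl]-3-hydroxy-3-[2-(methoxymethoxy)phenyl]propan-1-one | COCOc1ccccc1[C@H](O)CC(=O)c1c(OC)cc(OCOC)c(Cl)c1OCOC
F7 | step 10 | (3R)-1-[3-chloro-2-hydroxy-6-methoxy-4-(methoxymethoxy)phenyl]-3-hydroxy-3-[2-(methoxymethoxy)phenyl]propan-1-one | COCOc1ccccc1[C@H](O)CC(=O)c1c(OC)cc(OCOC)c(Cl)c1O
F8 | step 12 | 7-[(tert-butyldimethylsilyl)oxy]-8-chloro-5-methoxy-4H-chromen-4-one | CC(C)(C)[Si](C)(C)Oc1cc(OC)c2c(=O)ccoc2c1Cl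
F9 | step 12 | (2S)-7-[(tert-butyldimethylsilyl)oxy]-2-{2-[(tert-butyldimethylsilyl)oxy]phenyl}-8-chloro-5-methoxy-2,3-dihydro-4H-chromen-4-one | CC(C)(C)[Si](C)(C)Oc1cc(OC)c2c(c1Cl)O[C@H](c1ccccc1O[Si](C)(C)C(C)(C)C)CC2=O
F10 | step 12 | (2S)-7-[(tert-butyldimethylsilyl)oxy]-2-{2-[(tert-butyldimethylsilyl)oxy]phenyl}-5-methoxy-8-[(2R)-5-methyl-2-(prop-1-en-2-yl)hex-4-en-1-yl]-2,3-dihydro-4H-chromen-4-one | C=C(C)[C@H](CC=C(C)C)Cc1c(O[Si](C)(C)C(C)(C)C)cc(OC)c2c1O[C@H](c1ccccc1O[Si](C)(C)C(C)(C)C)CC2=O
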